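**Retrosynthetic overview**

1. Target 18 comes from keto lactone 15 by hydrogenolysis of the O-benzyl group and of the aryl ketone, which stands in place of the benzylic CH2 between lactone C4 and ring B.
2. The route rests on that benzylic carbon between C4 and ring B: carried as a ketone it makes C4–H the most acidic C–H, so C5 and O1 enter together as formaldehyde (C4–C5 aldol, O1–C2 lactonization of keto ester 11).
3. Keto ester 11 comes from imide 7 and bromoketone 8 by auxiliary-controlled alkylation, which forms C3–C4 and sets C3, followed by methanolysis.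
4. Imide 7 comes from isoferulic acid 1 (ring A and the C3 side chain) by hydrogenation, benzylation and acylation of auxiliary 5.
5. Ring order: rings A and B are bought; the lactone ring (O1, C2, C3, C4, C5) is the only ring formed, in step 6.

Key step: step 6

Assumption: the target SMILES is read as the trans (3R,4R) lactone. Lactone numbering is O1, C2 (C=O), C3, C4, C5; ring A is the 3-hydroxy-4-methoxyphenyl ring on the C3 benzyl group and ring B is the 3,4-dimethoxyphenyl ring on the C4 benzyl group.

**Route**

Step 1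
Reactants: 1 isoferulic acid ((E)-3-(3-hydroxy-4-methoxyphenyl)acrylic acid)
Product: 2 3-(3-hydroxy-4-methoxyphenyl)propanoic acid
Conditions: H2 (1 atm), 10% Pd/C, MeOH, rt
Reagents that add atoms: none
Why: Heterogeneous catalytic hydrogenation of the cinnamic acid C=C should proceed cleanly, since phenol, acid and arene are inert under these conditions.

Step 2
Reactants: 2 3-(3-hydroxy-4-methoxyphenyl)propanoic acid
Product: 4 3-(3-benzyloxy-4-methoxyphenyl)propanoic acid, via benzyl ester 3 (not isolated)
Conditions: BnBr (2.3 equiv), K2CO3, DMF, 60 °C; then 2 M NaOH, MeOH, 60 °C; then HCl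
Reagents that add atoms: benzyl bromide, BrCc1ccccc1
Why: Williamson O-alkylation benzylates both the phenoxide and the carboxylate, and ester saponification in the same pot then frees the acid while the aryl benzyl ether is stable to hydroxide.

Step 3
Reactants: 4 3-(3-benzyloxy-4-methoxyphenyl)propanoic acid; 5 (S)-4-benzyloxazolidin-2-one
Product: 7 (S)-4-benzyl-3-[3-(3-benzyloxy-4-methoxyphenyl)propanoyl]oxazolidin-2-one, via mixed pivalic anhydride 6 (not isolated)
Conditions: PivCl, Et3N, THF, −20 °C; then 5, LiCl, −20 °C to rt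
Reagents that add atoms: none
Why: N-Acylation of the oxazolidinone through the mixed pivalic anhydride (LiCl/Et3N protocol) should occur at the less hindered acyl carbon of 6; the auxiliary stereocentre is not involved.

Step 4
Reactants: 7 (S)-4-benzyl-3-[3-(3-benzyloxy-4-methoxyphenyl)propanoyl]oxazolidin-2-one; 8 2-bromo-1-(3,4-dimethoxyphenyl)ethanone
Product: 10 (S)-4-benzyl-3-[(R)-2-(3-benzyloxy-4-methoxybenzyl)-4-(3,4-dimethoxyphenyl)-4-oxobutanoyl]oxazolidin-2-one, via sodium (Z)-enolate 9 (not isolated)
Conditions: NaN(SiMe3)2 (1.05 equiv), THF, −78 °C; then 8, −78 to −40 °C; AcOH quench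
Reagents that add atoms: none
Why: Evans asymmetric alkylation: the chelated sodium (Z)-enolate 9 should be attacked in an SN2 reaction by the highly reactive alpha-bromoketone on the face opposite the C4 benzyl group of the auxiliary, which sets the new centre (the future lactone C3) as R.

Step 5
Reactants: 10 (S)-4-benzyl-3-[(R)-2-(3-benzyloxy-4-methoxybenzyl)-4-(3,4-dimethoxyphenyl)-4-oxobutanoyl]oxazolidin-2-one
Product: 11 methyl (R)-2-(3-benzyloxy-4-methoxybenzyl)-4-(3,4-dimethoxyphenyl)-4-oxobutanoate
Conditions: MeOMgBr (from MeMgBr added to MeOH), MeOH–CH2Cl2, 0 °C to rt; 1 M HCl quench at 0 °C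
Reagents that add atoms: methanol (delivered as MeOMgBr), CO
Why: Transesterification of the N-acyl oxazolidinone with the magnesium methoxide is chelation-directed to the exocyclic carbonyl and is too weakly basic to enolize the alpha-centre or the ketone, so 11 should form with the R centre intact and auxiliary 5 is recovered.

Step 6
Reactants: 11 methyl (R)-2-(3-benzyloxy-4-methoxybenzyl)-4-(3,4-dimethoxyphenyl)-4-oxobutanoate; 12 formaldehyde (37% aqueous solution)
Product: 15 (3R,4R)-3-(3-benzyloxy-4-methoxybenzyl)-4-(3,4-dimethoxybenzoyl)dihydrofuran-2(3H)-one, via hydroxymethyl keto ester 13 (not isolated), via cis keto lactone 14 (not isolated)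
Conditions: 37% aq. HCHO (1.2 equiv), K2CO3 (0.3 equiv), THF–H2O, 0 °C to rt; then 1 M HCl, rt
Reagents that add atoms: formaldehyde (compound 12), C=O
Why: Carbonate (hydroxide at equilibrium) reversibly deprotonates C4, the only enolizable position of the aryl ketone because its other alpha-position is ring B, and the enolate adds to formaldehyde in a crossed (Tollens-type) aldol that forms C4–C5 and gives 13. The new primary hydroxyl then attacks the methyl ester carbonyl in a 5-exo-trig acyl substitution that forms O1–C2, expels methanol and closes the lactone ring; the closest known reaction type is the base-mediated hydroxymethylation–lactonization of 3-aroylpropanoic acids and esters to 4-aroylbutyrolactones. C3 is not a new centre and should be kept, because it is alpha only to an ester or lactone carbonyl, which carbonate does not enolize at a useful rate. The new centre C4 stays alpha to the ketone, so cis isomer 14 should equilibrate through the ketone enolate to trans 15, the thermodynamic arrangement relative to the fixed C3 benzyl group (substrate control). The step needs mono-hydroxymethylation without dehydration: formaldehyde is kept to a small excess, the hindered tertiary C4–H of the lactone is enolized more slowly than the CH2 of 11, a second aldol would be reversible, and lactonization removes the beta-hydroxy ketone before it can lose water, while ring-opening beta-elimination of the lactone is the reverse of a 5-endo-trig closure and is stereoelectronically disfavoured. The acidic work-up recloses any hydroxy acid formed by partial saponification.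

Step 7
Reactants: 15 (3R,4R)-3-(3-benzyloxy-4-methoxybenzyl)-4-(3,4-dimethoxybenzoyl)dihydrofuran-2(3H)-one
Product: 18 prestegane A [(3R,4R)-4-(3,4-dimethoxybenzyl)-3-(3-hydroxy-4-methoxybenzyl)dihydrofuran-2(3H)-one], via phenolic keto lactone 16 (not isolated), via benzylic carbinol 17 (not isolated)
Conditions: H2 (3 atm), 10% Pd/C, AcOH, HClO4 (cat.), rt
Reagents that add atoms: none
Why: Acid-assisted heterogeneous hydrogenolysis should first cleave the aryl benzyl ether and then take the electron-rich aryl ketone through the benzylic carbinol to CH2 (benzylic C–O hydrogenolysis), neither C3 nor C4 being a reacting centre, so the trans (3R,4R) configuration is carried into the target.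

**Compound list**

1 | isoferulic acid | COc1ccc(/C=C/C(=O)O)cc1O | starting material
2 | 3-(3-hydroxy-4-methoxyphenyl)propanoic acid | COc1ccc(CCC(=O)O)cc1O | intermediate
3 | benzyl 3-(3-benzyloxy-4-methoxyphenyl)propanoate | COc1ccc(CCC(=O)OCc2ccccc2)cc1OCc1ccccc1 | intermediate
4 | 3-(3-benzyloxy-4-methoxyphenyl)propanoic acid | COc1ccc(CCC(=O)O)cc1OCc1ccccc1 | intermediate
5 | (S)-4-benzyloxazolidin-2-one | O=C1N[C@@H](Cc2ccccc2)CO1 | starting material
6 | 3-(3-benzyloxy-4-methoxyphenyl)propanoic pivalic anhydride | COc1ccc(CCC(=O)OC(=O)C(C)(C)C)cc1OCc1ccccc1 | intermediate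
7 | (S)-4-benzyl-3-[3-(3-benzyloxy-4-methoxyphenyl)propanoyl]oxazolidin-2-one | O=C1OC[C@H](Cc2ccccc2)N1C(=O)CCc1ccc(OC)c(OCc2ccccc2)c1 | intermediate
8 | 2-bromo-1-(3,4-dimethoxyphenyl)ethanone | COc1ccc(C(=O)CBr)cc1OC | starting material
9 | sodium (Z)-enolate of 7 | [Na+].[O-]/C(=C\Cc1ccc(OC)c(OCc2ccccc2)c1)N1C(=O)OC[C@@H]1Cc1ccccc1 | intermediate
10 | (S)-4-benzyl-3-[(R)-2-(3-benzyloxy-4-methoxybenzyl)-4-(3,4-dimethoxyphenyl)-4-oxobutanoyl]oxazolidin-2-one | O=C1OC[C@H](Cc2ccccc2)N1C(=O)[C@H](Cc1ccc(OC)c(OCc2ccccc2)c1)CC(=O)c1ccc(OC)c(OC)c1 | intermediate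
11 | methyl (R)-2-(3-benzyloxy-4-methoxybenzyl)-4-(3,4-dimethoxyphenyl)-4-oxobutanoate | COC(=O)[C@H](Cc1ccc(OC)c(OCc2ccccc2)c1)CC(=O)c1ccc(OC)c(OC)c1 | intermediate
12 | formaldehyde | C=O | starting material
13 | methyl (2R)-2-(3-benzyloxy-4-methoxybenzyl)-4-(3,4-dimethoxyphenyl)-3-(hydroxymethyl)-4-oxobutanoate (both C3 epimers) | COC(=O)[C@H](Cc1ccc(OC)c(OCc2ccccc2)c1)C(CO)C(=O)c1ccc(OC)c(OC)c1 | intermediate
14 | (3R,4S)-3-(3-benzyloxy-4-methoxybenzyl)-4-(3,4-dimethoxybenzoyl)dihydrofuran-2(3H)-one (cis) | COc1ccc(C[C@H]2C(=O)OC[C@H]2C(=O)c2ccc(OC)c(OC)c2)cc1OCc1ccccc1 | intermediate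
15 | (3R,4R)-3-(3-benzyloxy-4-methoxybenzyl)-4-(3,4-dimethoxybenzoyl)dihydrofuran-2(3H)-one (trans) | COc1ccc(C[C@H]2C(=O)OC[C@@H]2C(=O)c2ccc(OC)c(OC)c2)cc1OCc1ccccc1 | intermediate
16 | (3R,4R)-4-(3,4-dimethoxybenzoyl)-3-(3-hydroxy-4-methoxybenzyl)dihydrofuran-2(3H)-one | COc1ccc(C[C@H]2C(=O)OC[C@@H]2C(=O)c2ccc(OC)c(OC)c2)cc1O | intermediate
17 | (3R,4R)-4-[(3,4-dimethoxyphenyl)(hydroxy)methyl]-3-(3-hydroxy-4-methoxybenzyl)dihydrofuran-2(3H)-one (both carbinol epimers) | COc1ccc(C[C@H]2C(=O)OC[C@@H]2C(O)c2ccc(OC)c(OC)c2)cc1O | intermediate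
18 | prestegane A, (3R,4R)-4-(3,4-dimethoxybenzyl)-3-(3-hydroxy-4-methoxybenzyl)dihydrofuran-2(3H)-one | COc1ccc(C[C@H]2C(=O)OC[C@@H]2Cc2ccc(OC)c(OC)c2)cc1O | target

**Totals**

Total step count: 7. Longest linear sequence: 7 steps (1 to 18).

**Steps most likely to fail**

Step 6 (key step). Under carbonate the enolization of the electron-rich aryl ketone may be slow. A second formaldehyde may add at C4, or the open aldol may lose water to an alpha-methylene ketone before the ring closes. The fallback separates enolization from C–C bond formation. It sets out from 11: soft enolization with Me3SiOTf and Et3N (CH2Cl2, 0 °C) should silylate only the ketone and give methyl (R,Z)-2-(3-benzyloxy-4-methoxybenzyl)-4-(3,4-dimethoxyphenyl)-4-(trimethylsilyloxy)but-3-enoate F1. A Mukaiyama aldol with aqueous formaldehyde and Sc(OTf)3 (cat.) in THF–H2O should then give 13, and only one hydroxymethyl group can enter because the silyl enol ether reacts once. TsOH (cat.) in CH2Cl2 should close the lactone and DBU (cat.) should equilibrate 14 to the trans isomer, so the fallback returns to the route at 15.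

Step 4. The acidic alpha-bromoketone may transfer a proton to the enolate, the enolate may attack the ketone carbonyl (Darzens-type pathway), or a second alkylation may occur, each lowering conversion. The fallback brings in the aryl ketone after the stereocentre is set and sets out from 7 (through enolate 9):
- Alkylation with tert-butyl bromoacetate (THF, −78 °C) should give tert-butyl (R)-3-(3-benzyloxy-4-methoxybenzyl)-4-[(S)-4-benzyl-2-oxooxazolidin-3-yl]-4-oxobutanoate F2, with the same facial control.
- MeOMgBr in MeOH should give 4-tert-butyl 1-methyl (R)-2-(3-benzyloxy-4-methoxybenzyl)succinate F3.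
- TFA in CH2Cl2 (0 °C to rt) should free (R)-3-(3-benzyloxy-4-methoxybenzyl)-4-methoxy-4-oxobutanoic acid F4.
- Oxalyl chloride with DMF (cat.) should give methyl (R)-2-(3-benzyloxy-4-methoxybenzyl)-4-chloro-4-oxobutanoate F5.
- Acyl Suzuki coupling with 3,4-dimethoxyphenylboronic acid (Pd(PPh3)4 cat., Cs2CO3, dry toluene, 100 °C) should form the aryl ketone, so the fallback returns to the route at 11.

Step 7. The reduction may stall at the carbinol. The acid may also ionize the carbinol with loss of the C4 proton, and hydrogenation of the resulting styrene from the less hindered face would erode the trans configuration at C4. Migration of the lactone acyl group onto the transient carbinol oxygen is possible too, but it should converge on 18 after benzylic C–O hydrogenolysis and relactonization. The fallback avoids any benzylic cation and sets out from 15. Neutral hydrogenolysis (H2 1 atm, Pd/C, EtOAc, rt) should remove only the benzyl group and give 16. Ethane-1,2-dithiol with BF3·OEt2 (CH2Cl2, 0 °C to rt) should give (3R,4R)-4-[2-(3,4-dimethoxyphenyl)-1,3-dithiolan-2-yl]-3-(3-hydroxy-4-methoxybenzyl)dihydrofuran-2(3H)-one F6. Desulfurization with Raney Ni (EtOH, reflux) should then give the CH2 group, so the fallback returns to the route at 18.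

**Further compounds**

F1 | step 6 | methyl (R,Z)-2-(3-benzyloxy-4-methoxybenzyl)-4-(3,4-dimethoxyphenyl)-4-(trimethylsilyloxy)but-3-enoate | COC(=O)[C@H](Cc1ccc(OC)c(OCc2ccccc2)c1)/C=C(\O[Si](C)(C)C)c1ccc(OC)c(OC)c1
F2 | step 4 | tert-butyl (R)-3-(3-benzyloxy-4-methoxybenzyl)-4-[(S)-4-benzyl-2-oxooxazolidin-3-yl]-4-oxobutanoate | O=C1OC[C@H](Cc2ccccc2)N1C(=O)[C@H](Cc1ccc(OC)c(OCc2ccccc2)c1)CC(=O)OC(C)(C)C
F3 | step 4 | 4-tert-butyl 1-methyl (R)-2-(3-benzyloxy-4-methoxybenzyl)succinate | COC(=O)[C@H](Cc1ccc(OC)c(OCc2ccccc2)c1)CC(=O)OC(C)(C)C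
F4 | step 4 | (R)-3-(3-benzyloxy-4-methoxybenzyl)-4-methoxy-4-oxobutanoic acid | COC(=O)[C@H](Cc1ccc(OC)c(OCc2ccccc2)c1)CC(=O)O
F5 | step 4 | methyl (R)-2-(3-benzyloxy-4-methoxybenzyl)-4-chloro-4-oxobutanoate | COC(=O)[C@H](Cc1ccc(OC)c(OCc2ccccc2)c1)CC(=O)Cl
F6 | step 7 | (3R,4R)-4-[2-(3,4-dimethoxyphenyl)-1,3-dithiolan-2-yl]-3-(3-hydroxy-4-methoxybenzyl)dihydrofuran-2(3H)-one | COc1ccc(C[C@H]2C(=O)OC[C@@H]2C3(SCCS3)c4ccc(OC)c(OC)c4)cc1O
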